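The earlier runs and the new flask are simulated with made-up constants; scatter was added.

At 10.0 min grey held more product than green, 47.4 % against 15.5 %. The new flasks, north-west and north-east, lie between those runs in temperature, so I asked how much faster grey's clock ran.

| flask | substrate | capture agent | temperature | remark | time |
|---|---|---|---|---|---|
| green | 0.050 M | 5 mM | 20 °C | run made earlier |  |
| grey | 0.20 M | 5 mM | 31 °C | run made earlier |  |
| north-west | 0.10 M | 5.00 mM | 25 °C |  | 1.2 h |
| north-east | 0.10 M | 5.00 mM | 25 °C |  | 2.0 h |

- green (time / min: product / %, substrate / %): 10.0: 15.5, 61.2; 20.0: 29.3, 42.6; 50.0: 53.9, 15.4; 120: 85.1, 2.5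
- grey (time / min: product / %, substrate / %): 10.0: 47.4, 26.2; 20.0: 72.3, 7.6; 50.0: 95.2, 0.1; 120: 98.9, 0

(readings scatter by 1 percentage point)

- which one finishes higher in amount of product, in percent of the substrate charged ("neither" within 2 percentage points) (north-west / north-east / neither)
- amount of product at the end, in percent of the substrate charged, north-west
- amount of product at the end, in percent of the substrate charged, north-east

- the analysis behind the earlier runs scatters by 1 percentage point, standard deviation
- a reading or a percentage of product counts all its forms, free or not

I read the tables column against column. Substrate fell with a constant of 0.0345 min⁻¹ in green, between 10.0 min and 50.0 min, and 0.124 min⁻¹ in grey, between 10.0 min and 20.0 min, a ratio of 3.59. I then took the remainder, the charge minus the product. Its tail constant, an apparent first-order constant, was 0.0161 min⁻¹ in green from 50.0 min to 120 min and 0.0584 min⁻¹ in grey from 20.0 min to 50.0 min, a ratio of 3.63.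

The two columns gave nearly the same ratio, so I treated grey as green on a faster clock. The runs differ in both substrate and temperature, so putting the whole ratio on temperature was my assumption. Spreading its logarithm evenly over the degrees gave 1.79 at 25 °C: the clock factor, the green minutes that pass in one minute of a flask.

North-west's 72 min then counted as 129 min and north-east's 120 min as 215 min. Both lie past green's last reading, so I carried the remainder on from there with green's tail constant. That gave me 87.2 % of product in north-west and 96.8 % in north-east.

The forecast said 86 % and 94.5 %, with north-east higher, taking the flask at “about twice green's speed”. My figures stood above both.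

The flask gave 88.0 % in north-west and 96.4 % in north-east, so north-east finished higher.

    substrate → intermediate B (k = 5.40 × 10⁻⁴ s⁻¹, Ea = 83.0 kJ mol⁻¹)
    substrate → product (k = 5.90 × 10⁻⁴ s⁻¹, Ea = 86.0 kJ mol⁻¹)
    substrate ⇌ intermediate A (K = 0.120, k = 0.00120 s⁻¹, Ea = 98.0 kJ mol⁻¹, ΔH = −67.0 kJ mol⁻¹)
    capture agent + intermediate B → trapped intermediate (k = 0.00190 L mol⁻¹ s⁻¹, Ea = 69.0 kJ mol⁻¹)
    intermediate B → product (k = 4.80 × 10⁻⁴ s⁻¹, Ea = 100 kJ mol⁻¹)
    crystals ⇌ product, rate k6*(cs6 - [product]) while solid is left; crystals form when [product] > cs6 (solubility = 5.20 mM, k = 0.160 s⁻¹)
    (constants at 25 °C)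

Changing only the substrate charge from green to north-west's left product at 83.6 %, as in green at its last reading (83.6 %). I used the clock factor once more on north-west at 0.600 h: that is 64.6 min on green's clock, where the tail gives 63.6 %, and north-west held 66.5 %.

For a flask like north-west kept at 10 °C, I carried the same spreading down past green's temperature and reckoned a clock factor of 0.310, so that flask's own 72 min counts as 22.4 min, just past green's 20.0 min reading of 29.3 %. That flask gave 26.6 %.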